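**Retrosynthetic overview**
- Target ⇒ oxirane by nucleophilic epoxidation of a silylated para-quinol ⇒ para-quinol by enantioselective para-hydroxylation (dearomatization) of the fully assembled aromatic "proto" compound, as the last events, mirroring the late oxidations of the biosynthesis.
- Proto compound ⇒ cyclopentenone ring by intramolecular Claisen closure of a 5-aminolevulinate amide.
- Amide bonds ⇒ a 3-amino-4-hydroxyphenyl trienoic acid, methyl 5-aminolevulinate and 8-methylnonatrienoic acid; both trienes ⇒ enal + triethyl 4-phosphonocrotonate; phenol ⇐ aryl fluoride (SNAr); amine ⇐ nitro.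
- Ring order: benzene ring bought → cyclopentenone ring (step 7) → dearomatized cyclohexadienone (step 8) → oxirane (step 10).

Reading of the target: the tertiary OH and the epoxide oxygen lie on opposite ring faces, (1R,5S,6S) in 7-oxabicyclo[4.1.0]heptene numbering; the route is built for this diastereomer.

Assumption: the facial sense of the chiral iodane in step 8 cannot be predicted for this substrate; the C2-symmetric iodoarene ArI* = 2-iodo-1,3-bis[1-(mesitylcarbamoyl)ethoxy]benzene, CC(Oc1cccc(OC(C)C(=O)Nc2c(C)cc(C)cc2C)c1I)C(=O)Nc1c(C)cc(C)cc1C, is used as the enantiomer that gives the (R)-quinol (the SMILES omits the configuration of ArI*).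

Assumption: ArI* and methyl 5-aminolevulinate hydrochloride are bought.

**Step 1**
Reactants: 1 (E)-4-methylpent-2-enal; 2 triethyl 4-phosphonocrotonate
Product: 4 (2E,4E,6E)-8-methylnona-2,4,6-trienoic acid, via ethyl trienoate 3 (not isolated)
Conditions: 2, NaH, THF, 0 °C; then 1, −20 °C → rt; then LiOH, MeOH/H2O, 40 °C; then 1 M HCl
Reagents that add atoms: lithium hydroxide, [Li+].[OH-]
Why: Vinylogous Horner–Wadsworth–Emmons olefination forms the new C4=C5 bond E under the usual thermodynamic control of a stabilized phosphonate, the ester is saponified in the same flask, and the all-E acid is purified by crystallization.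

**Step 2**
Reactants: 5 4-fluoro-3-nitrobenzaldehyde; 6 (triphenylphosphoranylidene)acetaldehyde
Product: 7 (E)-3-(4-fluoro-3-nitrophenyl)prop-2-enal
Conditions: toluene, 80 °C
Reagents that add atoms: none
Why: Wittig reaction of a carbonyl-stabilized ylide gives the E-enal, and the electron-poor nitrobenzaldehyde reacts far faster than the enal product, so a second homologation stays minor.

**Step 3**
Reactants: 7 (E)-3-(4-fluoro-3-nitrophenyl)prop-2-enal; 2 triethyl 4-phosphonocrotonate
Product: 9 (2E,4E,6E)-7-(4-hydroxy-3-nitrophenyl)hepta-2,4,6-trienoic acid, via fluoro nitro trienoate 8 (not isolated)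
Conditions: 2, NaH, THF, 0 °C; then 7, −20 °C → rt; then KOH (aq), DMSO, 50 °C; then 1 M HCl
Reagents that add atoms: potassium hydroxide, [K+].[OH-]
Why: Horner–Wadsworth–Emmons olefination sets the new double bond E, and in the same flask hydroxide replaces fluoride by SNAr (activated by the ortho-nitro group and the para trienoate) and saponifies the ester, so the deactivating phenoxide appears only after both olefinations.

**Step 4**
Reactants: 9 (2E,4E,6E)-7-(4-hydroxy-3-nitrophenyl)hepta-2,4,6-trienoic acid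
Product: 10 (2E,4E,6E)-7-(3-amino-4-hydroxyphenyl)hepta-2,4,6-trienoic acid
Conditions: Fe powder, NH4Cl, EtOH/H2O, 70 °C; used at once
Reagents that add atoms: none
Why: Béchamp-type iron reduction is selective for the nitro group and leaves the conjugated trienoic acid untouched, and the air-sensitive aminophenol is acylated without storage.

**Step 5**
Reactants: 10 (2E,4E,6E)-7-(3-amino-4-hydroxyphenyl)hepta-2,4,6-trienoic acid; 4 (2E,4E,6E)-8-methylnona-2,4,6-trienoic acid
Product: 12 (2E,4E,6E)-7-{4-hydroxy-3-[(2E,4E,6E)-8-methylnona-2,4,6-trienamido]phenyl}hepta-2,4,6-trienoic acid, via trienoyl chloride 11 (not isolated)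
Conditions: 4, (COCl)2, cat. DMF, CH2Cl2, 0 °C → rt, evaporate; then 10, NaHCO3, THF/H2O, 0 °C; then 1 M HCl
Reagents that add atoms: none
Why: Schotten–Baumann N-acylation through the acid chloride succeeds because at pH 8 the aniline nitrogen is far more nucleophilic than the phenol or the carboxylate.

**Step 6**
Reactants: 12 (2E,4E,6E)-7-{4-hydroxy-3-[(2E,4E,6E)-8-methylnona-2,4,6-trienamido]phenyl}hepta-2,4,6-trienoic acid; 13 methyl 5-amino-4-oxopentanoate hydrochloride
Product: 14 methyl 5-[(2E,4E,6E)-7-{4-hydroxy-3-[(2E,4E,6E)-8-methylnona-2,4,6-trienamido]phenyl}hepta-2,4,6-trienamido]-4-oxopentanoate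
Conditions: DIC, HOBt, NaHCO3, DMF, 0 °C → rt
Reagents that add atoms: none
Why: Carbodiimide/HOBt amide coupling in which the α-amino ketone is released from its salt only in the presence of the active ester, which outruns its self-condensation to a dihydropyrazine.

**Step 7**
Reactants: 14 methyl 5-[(2E,4E,6E)-7-{4-hydroxy-3-[(2E,4E,6E)-8-methylnona-2,4,6-trienamido]phenyl}hepta-2,4,6-trienamido]-4-oxopentanoate
Product: 15 (2E,4E,6E)-N-{2-hydroxy-5-[(1E,3E,5E)-7-[(2-hydroxy-5-oxocyclopent-1-en-1-yl)amino]-7-oxohepta-1,3,5-trien-1-yl]phenyl}-8-methylnona-2,4,6-trienamide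
Conditions: KOtBu (4.5 equiv), THF/DMF, 0 °C → rt; then aq. HCl to pH 3
Reagents that add atoms: none
Why: Proposed new method: the enolate at C5 of the aminolevulinate unit (the most acidic C–H, flanked by ketone and amide nitrogen) attacks the methyl ester in a 5-exo-trig intramolecular Claisen (Dieckmann-type) condensation that copies the biosynthetic cyclization of 5-aminolevulinate, and irreversible deprotonation of the resulting 2-amido-1,3-dione drives it; the closest known reaction is the alkoxide-mediated cyclization of 4-oxoalkanoate esters to 2-substituted cyclopentane-1,3-diones; no stereocenter is formed.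

**Step 8**
Reactants: 15 (2E,4E,6E)-N-{2-hydroxy-5-[(1E,3E,5E)-7-[(2-hydroxy-5-oxocyclopent-1-en-1-yl)amino]-7-oxohepta-1,3,5-trien-1-yl]phenyl}-8-methylnona-2,4,6-trienamide
Product: 16 (2E,4E,6E)-N-[(3R)-3-hydroxy-3-[(1E,3E,5E)-7-[(2-hydroxy-5-oxocyclopent-1-en-1-yl)amino]-7-oxohepta-1,3,5-trien-1-yl]-6-oxocyclohexa-1,4-dien-1-yl]-8-methylnona-2,4,6-trienamide
Conditions: ArI* (1.2 equiv, handedness selected for 16), mCPBA (1.1 equiv), AcOH, CH2Cl2, rt, 3 h; then 15, H2O (10 equiv), CH2Cl2/MeCN, −30 °C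
Reagents that add atoms: water, O
Why: Proposed new method: ligand exchange places the phenol oxygen on the trivalent iodine centre of the preformed C2-symmetric diacetoxy-λ3-iodane and water attacks the para carbon while the chiral iodanyl group is still attached, so that the folded lactamide arms expose one face of C4 and set the (R) carbinol centre before the iodoarene departs; the closest known reactions are para-quinol formation from 4-substituted phenols with PhI(OAc)2 in aqueous acetonitrile and chiral aryl iodide-mediated enantioselective hydroxylative phenol dearomatization; the peracid is consumed before the polyene is added.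

**Step 9**
Reactants: 16 (2E,4E,6E)-N-[(3R)-3-hydroxy-3-[(1E,3E,5E)-7-[(2-hydroxy-5-oxocyclopent-1-en-1-yl)amino]-7-oxohepta-1,3,5-trien-1-yl]-6-oxocyclohexa-1,4-dien-1-yl]-8-methylnona-2,4,6-trienamide
Product: 18 (2E,4E,6E)-N-[(3R)-3-[(1E,3E,5E)-7-[(2-hydroxy-5-oxocyclopent-1-en-1-yl)amino]-7-oxohepta-1,3,5-trien-1-yl]-6-oxo-3-[(triethylsilyl)oxy]cyclohexa-1,4-dien-1-yl]-8-methylnona-2,4,6-trienamide, via bis-silyl ether 17 (not isolated)
Conditions: TESOTf (2.5 equiv), 2,6-lutidine, CH2Cl2, −78 → −20 °C; then MeOH, 0 °C; aq. NaHCO3 work-up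
Reagents that add atoms: triethylsilyl trifluoromethanesulfonate, CC[Si](CC)(CC)OS(=O)(=O)C(F)(F)F
Why: Silyl ether formation with a silyl triflate caps the accessible tertiary carbinol (three sp2 neighbours) and the enol, and methanol then cleaves only the labile vinylogous silyl ester, leaving the C4 stereocenter untouched.

**Step 10**
Reactants: 18 (2E,4E,6E)-N-[(3R)-3-[(1E,3E,5E)-7-[(2-hydroxy-5-oxocyclopent-1-en-1-yl)amino]-7-oxohepta-1,3,5-trien-1-yl]-6-oxo-3-[(triethylsilyl)oxy]cyclohexa-1,4-dien-1-yl]-8-methylnona-2,4,6-trienamide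
Product: 20 (2E,4E,6E)-N-[(1R,5S,6S)-5-hydroxy-5-[(1E,3E,5E)-7-[(2-hydroxy-5-oxocyclopent-1-en-1-yl)amino]-7-oxohepta-1,3,5-trien-1-yl]-2-oxo-7-oxabicyclo[4.1.0]hept-3-en-3-yl]-8-methylnona-2,4,6-trienamide (CNP0215439.3), via silylated epoxide 19 (not isolated)
Conditions: TBHP (anhydrous, decane), DBU, CH2Cl2, 0 °C; then HF·pyridine, pyridine, THF, 0 °C → rt
Reagents that add atoms: tert-butyl hydroperoxide, CC(C)(C)OO
Why: Weitz–Scheffer nucleophilic epoxidation in which the tert-butylperoxide anion adds to C5 of the only enone not deactivated by the amide nitrogen, from the face opposite the bulky silyloxy group that can no longer deliver the reagent by hydrogen bonding, and enolate closure gives the cis-fused oxirane anti to the C4 oxygen, after which buffered HF removes the silyl group without forming the alkoxide that could start a Payne rearrangement.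

**Compound list**
1 | (E)-4-methylpent-2-enal | CC(C)/C=C/C=O | starting material
2 | triethyl 4-phosphonocrotonate [ethyl (E)-4-(diethoxyphosphoryl)but-2-enoate] | CCOC(=O)/C=C/CP(=O)(OCC)OCC | starting material
3 | ethyl (2E,4E,6E)-8-methylnona-2,4,6-trienoate | CC(C)/C=C/C=C/C=C/C(=O)OCC | intermediate
4 | (2E,4E,6E)-8-methylnona-2,4,6-trienoic acid | CC(C)/C=C/C=C/C=C/C(=O)O | intermediate
5 | 4-fluoro-3-nitrobenzaldehyde | O=Cc1ccc(F)c([N+](=O)[O-])c1 | starting material
6 | (triphenylphosphoranylidene)acetaldehyde | O=CC=P(c1ccccc1)(c1ccccc1)c1ccccc1 | starting material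
7 | (E)-3-(4-fluoro-3-nitrophenyl)prop-2-enal | O=C/C=C/c1ccc(F)c([N+](=O)[O-])c1 | intermediate
8 | ethyl (2E,4E,6E)-7-(4-fluoro-3-nitrophenyl)hepta-2,4,6-trienoate | CCOC(=O)/C=C/C=C/C=C/c1ccc(F)c([N+](=O)[O-])c1 | intermediate
9 | (2E,4E,6E)-7-(4-hydroxy-3-nitrophenyl)hepta-2,4,6-trienoic acid | OC(=O)/C=C/C=C/C=C/c1ccc(O)c([N+](=O)[O-])c1 | intermediate
10 | (2E,4E,6E)-7-(3-amino-4-hydroxyphenyl)hepta-2,4,6-trienoic acid | Nc1cc(/C=C/C=C/C=C/C(=O)O)ccc1O | intermediate
11 | (2E,4E,6E)-8-methylnona-2,4,6-trienoyl chloride | CC(C)/C=C/C=C/C=C/C(=O)Cl | intermediate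
12 | (2E,4E,6E)-7-{4-hydroxy-3-[(2E,4E,6E)-8-methylnona-2,4,6-trienamido]phenyl}hepta-2,4,6-trienoic acid | CC(C)/C=C/C=C/C=C/C(=O)Nc1cc(/C=C/C=C/C=C/C(=O)O)ccc1O | intermediate
13 | methyl 5-amino-4-oxopentanoate hydrochloride (methyl 5-aminolevulinate hydrochloride) | COC(=O)CCC(=O)CN.Cl | starting material
14 | methyl 5-[(2E,4E,6E)-7-{4-hydroxy-3-[(2E,4E,6E)-8-methylnona-2,4,6-trienamido]phenyl}hepta-2,4,6-trienamido]-4-oxopentanoate | CC(C)/C=C/C=C/C=C/C(=O)Nc1cc(/C=C/C=C/C=C/C(=O)NCC(=O)CCC(=O)OC)ccc1O | intermediate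
15 | (2E,4E,6E)-N-{2-hydroxy-5-[(1E,3E,5E)-7-[(2-hydroxy-5-oxocyclopent-1-en-1-yl)amino]-7-oxohepta-1,3,5-trien-1-yl]phenyl}-8-methylnona-2,4,6-trienamide (aromatic proto compound) | CC(C)/C=C/C=C/C=C/C(=O)Nc1cc(/C=C/C=C/C=C/C(=O)NC2=C(O)CCC2=O)ccc1O | intermediate
16 | (2E,4E,6E)-N-[(3R)-3-hydroxy-3-[(1E,3E,5E)-7-[(2-hydroxy-5-oxocyclopent-1-en-1-yl)amino]-7-oxohepta-1,3,5-trien-1-yl]-6-oxocyclohexa-1,4-dien-1-yl]-8-methylnona-2,4,6-trienamide ((R)-para-quinol) | CC(C)/C=C/C=C/C=C/C(=O)NC1=C[C@@](O)(/C=C/C=C/C=C/C(=O)NC2=C(O)CCC2=O)C=CC1=O | intermediate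
17 | (2E,4E,6E)-N-[(3R)-6-oxo-3-[(1E,3E,5E)-7-oxo-7-({5-oxo-2-[(triethylsilyl)oxy]cyclopent-1-en-1-yl}amino)hepta-1,3,5-trien-1-yl]-3-[(triethylsilyl)oxy]cyclohexa-1,4-dien-1-yl]-8-methylnona-2,4,6-trienamide | CC(C)/C=C/C=C/C=C/C(=O)NC1=C[C@@](O[Si](CC)(CC)CC)(/C=C/C=C/C=C/C(=O)NC2=C(O[Si](CC)(CC)CC)CCC2=O)C=CC1=O | intermediate
18 | (2E,4E,6E)-N-[(3R)-3-[(1E,3E,5E)-7-[(2-hydroxy-5-oxocyclopent-1-en-1-yl)amino]-7-oxohepta-1,3,5-trien-1-yl]-6-oxo-3-[(triethylsilyl)oxy]cyclohexa-1,4-dien-1-yl]-8-methylnona-2,4,6-trienamide | CC(C)/C=C/C=C/C=C/C(=O)NC1=C[C@@](O[Si](CC)(CC)CC)(/C=C/C=C/C=C/C(=O)NC2=C(O)CCC2=O)C=CC1=O | intermediate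
19 | (2E,4E,6E)-N-[(1R,5S,6S)-5-[(1E,3E,5E)-7-[(2-hydroxy-5-oxocyclopent-1-en-1-yl)amino]-7-oxohepta-1,3,5-trien-1-yl]-2-oxo-5-[(triethylsilyl)oxy]-7-oxabicyclo[4.1.0]hept-3-en-3-yl]-8-methylnona-2,4,6-trienamide | CC(C)/C=C/C=C/C=C/C(=O)NC1=C[C@@](O[Si](CC)(CC)CC)(/C=C/C=C/C=C/C(=O)NC2=C(O)CCC2=O)[C@H]2O[C@H]2C1=O | intermediate
20 | (2E,4E,6E)-N-[(1R,5S,6S)-5-hydroxy-5-[(1E,3E,5E)-7-[(2-hydroxy-5-oxocyclopent-1-en-1-yl)amino]-7-oxohepta-1,3,5-trien-1-yl]-2-oxo-7-oxabicyclo[4.1.0]hept-3-en-3-yl]-8-methylnona-2,4,6-trienamide (CNP0215439.3; OH anti to the epoxide oxygen) | CC(C)/C=C/C=C/C=C/C(=O)NC1=C[C@@](O)(/C=C/C=C/C=C/C(=O)NC2=C(O)CCC2=O)[C@H]2O[C@H]2C1=O | target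

**Step count and risk**
Total step count: 10. Longest linear sequence: 9 steps (steps 2–10, from 5).

Three steps most likely to fail, most risky first:

Step 8. The trienyl-stabilized phenoxenium ion may leave the iodane before water adds, which would erode the enantioselectivity, and the enolic cyclopentenone may be oxidized in competition. Fallback: abandon asymmetric induction at this point. Setting out from 15, PhI(OAc)2 in MeCN/H2O at 0 °C gives the racemic quinol F1. Preparative chromatography on a chiral stationary phase (supercritical CO2/MeOH with 0.1% formic acid) separates it into 16, where the route is rejoined, and the (S)-quinol F2, which is set aside.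

Step 10. The silyl ether may shield too little, and the residual preference for attack syn to the C4 oxygen would then give the wrong diastereomer. Fallback: replace substrate control by catalyst control. Setting out from 18, the Weitz–Scheffer epoxidation is run under chiral ion-pair (phase-transfer) catalysis with TBHP, aqueous NaOH and toluene/CH2Cl2 at 0 °C. N-Benzylcinchoninium chloride is used above one equivalent so that it also carries the cyclopentenone enolate into the organic phase. The quaternary ammonium cation selects the face of C5=C6 independently of the C4 substituents, as it does on 2-acylamino-4,4-disubstituted cyclohexa-2,5-dienones. The cinchonidine-derived pseudo-enantiomer is taken if the sense is wrong, and the minor diastereomer is removed by chromatography. The product is 19, where the route is rejoined before the HF·pyridine treatment; no new compound arises.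

Step 7. The substrate is polyanionic and poorly soluble, and N-acyl lactam formation or aldol chemistry may compete. Fallback: close the five-membered ring first and form the amide afterwards. Setting out from 13, Boc2O/NaHCO3 gives methyl 5-[(tert-butoxycarbonyl)amino]-4-oxopentanoate F3. KOtBu in THF closes the same Claisen ring on this simple carbamate to tert-butyl (2-hydroxy-5-oxocyclopent-1-en-1-yl)carbamate F4. HCl in dioxane gives 2-amino-3-hydroxycyclopent-2-en-1-one hydrochloride F5. Coupling of F5 with acid 12 (DIC, HOBt, NaHCO3, DMF) gives 15, where the route is rejoined.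

**Further compounds**
F1 | step 8 | racemic (2E,4E,6E)-N-[3-hydroxy-3-[(1E,3E,5E)-7-[(2-hydroxy-5-oxocyclopent-1-en-1-yl)amino]-7-oxohepta-1,3,5-trien-1-yl]-6-oxocyclohexa-1,4-dien-1-yl]-8-methylnona-2,4,6-trienamide | CC(C)/C=C/C=C/C=C/C(=O)NC1=CC(O)(/C=C/C=C/C=C/C(=O)NC2=C(O)CCC2=O)C=CC1=O
F2 | step 8 | (2E,4E,6E)-N-[(3S)-3-hydroxy-3-[(1E,3E,5E)-7-[(2-hydroxy-5-oxocyclopent-1-en-1-yl)amino]-7-oxohepta-1,3,5-trien-1-yl]-6-oxocyclohexa-1,4-dien-1-yl]-8-methylnona-2,4,6-trienamide | CC(C)/C=C/C=C/C=C/C(=O)NC1=C[C@](O)(/C=C/C=C/C=C/C(=O)NC2=C(O)CCC2=O)C=CC1=O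
F0 | step 10 | none | none
F3 | step 7 | methyl 5-[(tert-butoxycarbonyl)amino]-4-oxopentanoate | COC(=O)CCC(=O)CNC(=O)OC(C)(C)C
F4 | step 7 | tert-butyl (2-hydroxy-5-oxocyclopent-1-en-1-yl)carbamate | CC(C)(C)OC(=O)NC1=C(O)CCC1=O
F5 | step 7 | 2-amino-3-hydroxycyclopent-2-en-1-one hydrochloride | NC1=C(O)CCC1=O.Cl
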